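Watch G against J.

common to all: X 1.55 M; L 16 mM

| run | J | remark | time |
|---|---|---|---|
| maple | 0.43 M | run made earlier |  |
| cedar | 0.68 M | run made earlier |  |
| flask | 0.31 M |  | 20 h |

| run | time / h | G / % | J / % | Q / % |
|---|---|---|---|---|
| maple | 1.00 | 15.8 | 82.7 | 0 |
| maple | 3.00 | 21.2 | 78.3 | 1.4 |
| maple | 6.00 | 17.0 | 80.9 | 1.7 |
| maple | 8.00 | 14.0 | 83.9 | 2.3 |
| maple | 12.0 | 9.5 | 88.0 | 3.4 |
| cedar | 1.00 | 15.6 | 84.0 | 1.1 |
| cedar | 3.00 | 20.2 | 78.6 | 0.7 |
| cedar | 6.00 | 15.9 | 80.9 | 1.0 |
| cedar | 8.00 | 14.4 | 83.8 | 2.8 |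
| cedar | 12.0 | 9.8 | 87.4 | 1.6 |

(readings scatter by 0.5 percentage points)

- what is said of G includes E
- what was read earlier has a scatter of 0.5 percentage points, one standard deviation
- candidate steps: J + X <-> G; J + X <-> Q; G + L <-> Q + L; 2 X -> Z; X + G <-> E

* the species in which most of what was charged as J, at 20 h sits (J / Q / G)
* the largest share itself, whichever of these holds it, in percent of the J charged

First G climbs: by 3.00 h the maple run reads G at 21.2% and J at 78.3%, the highest G among its readings. Next G falls and J returns. At 12.0 h G over J reads 0.108 in maple and 0.112 in cedar, though cedar was charged with 0.68 M of J against 0.43 M. So the ratio seems to follow X, which was charged alike and is not read. Among the candidate steps, two X meeting to give Z is a second-order loss, and such a loss alone leaves X falling as one over the time once past its first half-life. The ratio multiplied by the time should then stay level, and maple reads 1.26 h, 1.33 h and 1.30 h. The last readings of both runs average 1.32 h for this product of ratio and elapsed time, the hold. Q creeps meanwhile, its last readings in maple and cedar averaging 2.50%.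

For the flask at 20 h, my reckoning gives a ratio of 0.0660. With Q kept at that average, J comes to 91.5%.

The forecast says J at 91%, between 87.5% and 94%, since “the equilibrium is pulling back to J”.

The flask gives J at 91.8%, G at 4.93% and Q at 3.32%.

    J + X ⇌ G (K = 0.470 M⁻¹, k = 0.00320 M⁻¹ min⁻¹)
    J + X ⇌ Q (K = 1.50 M⁻¹, k = 1.10 × 10⁻⁴ M⁻¹ min⁻¹)
    G + L ⇌ Q + L, rate k3*[L]*[G] forward; the back reaction follows from the equilibrium constant (k = 0.00590 M⁻¹ min⁻¹)
    2 X → Z (k = 0.00570 M⁻¹ min⁻¹)
    X + G ⇌ E, settled at all times (K = 1.60 M⁻¹)

Just after the start, the flask uses X in the step to Z 18 times as fast as in the forward step from J and X to G. Half of the turnover to Z up to 20 h is done by 0.898 h, and at 20.0 h the flask keeps 5.46% of its X against 91.8% of its J. The hold of this flask is then 1.07 h, below the 1.32 h read earlier. The same charge left until 5.0 h stands at J 79.4% and G 18.9%, a hold of 1.19 h.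

(All runs were generated by integration for substances that don't exist; noise was put on by code.)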